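**Plan**

1. Retrosynthetic cuts, in order: the two ArO–SO2 bonds (phenol masks). Then, as one event, the bond between the tetrahydrofuran CH2 and the ring-fusion CH, together with the lactone O–CH(aryl) bond and the O–CH2 bond, which leads back to an open-chain syn β-hydroxy acid plus one formaldehyde carbon. Then the aldol Cα–C(OH) bond, and last the styryl C=C bond.
2. Feature used: the tetrahydrofuran CH2 lies between the ring oxygen and the ring-fusion CH, which is β to the lactone carbonyl and next to the lactone ArCH–O. The lactone ring is therefore the anti carbo-lactonisation adduct of an (E)-4-arylbut-3-enoic acid. Because the incoming carbon is bonded to the benzylic ring oxygen, it can be the O=CH2+ end of a cyclic acylal (a 1,3-dioxan-4-one) that ties this oxygen to the carboxyl group.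
3. Forward order: syringaldehyde → tosylate → (E)-styrylacetic acid → N-acyl oxazolidinone. An Evans syn aldol with O-tosylvanillin joins the two aryl halves, and hydrolysis gives the acid. One operation then builds the acylal, closes the tetrahydrofuran ring (C–C) and closes the lactone ring (C–O). Detosylation ends the route.
4. Stereochemistry: the (S)-4-benzyl oxazolidinone sets the ArCH–O and α-CH centres in the aldol. The ring-fusion CH–CH2 centre and the lactone ArCH–O centre are relayed from the α-centre and the (E)-alkene through cis-fusion and anti addition.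
5. Helpers: aryl tosylates (electron-poor rings that keep both benzylic C–O bonds from ionising) are removed in the last step. The trimethylsilyl groups and the acylal ring are consumed in the key step itself.

Key step: step 7

Remark on the chemistry: the SMILES is read as the (3S,3aR,6S,6aS) isomer, a cis-fused bicycle with both aryl groups on the convex face. Ts = 4-methylbenzenesulfonyl.

**Step 1**
Reactants: 1 syringaldehyde (4-hydroxy-3,5-dimethoxybenzaldehyde); 2 p-toluenesulfonyl chloride
Product: 3 4-formyl-2,6-dimethoxyphenyl 4-methylbenzenesulfonate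
Conditions: Et3N, DMAP (cat.), CH2Cl2, 0 °C → rt
Reagents that add atoms: p-toluenesulfonyl chloride (2), Cc1ccc(cc1)S(Cl)(=O)=O
Why: O-sulfonylation of a phenol, which installs a base-stable, electron-withdrawing mask that later keeps the styrene and the benzylic positions from ionising.

**Step 2**
Reactants: 3 4-formyl-2,6-dimethoxyphenyl 4-methylbenzenesulfonate; 4 (2-carboxyethyl)triphenylphosphonium bromide
Product: 5 (E)-4-[3,5-dimethoxy-4-(tosyloxy)phenyl]but-3-enoic acid
Conditions: 4, NaN(SiMe3)2 (2 equiv per 4), THF, 0 °C; then 3, −78 °C → rt; 1 M HCl work-up; recrystallisation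
Reagents that add atoms: (2-carboxyethyl)triphenylphosphonium bromide (4), OC(=O)CC[P+](c1ccccc1)(c1ccccc1)c1ccccc1.[Br-]
Why: Wittig olefination with the carboxylate-bearing ylide, which with aromatic aldehydes should give the (E)-β,γ-unsaturated acid preferentially, any (Z)-isomer being removed by crystallisation.

**Step 3**
Reactants: 5 (E)-4-[3,5-dimethoxy-4-(tosyloxy)phenyl]but-3-enoic acid; 6 (S)-4-benzyl-2-oxazolidinone
Product: 8 (S)-4-benzyl-3-{(E)-4-[3,5-dimethoxy-4-(tosyloxy)phenyl]but-3-enoyl}oxazolidin-2-one, via mixed pivalic anhydride 7 (not isolated)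
Conditions: t-BuCOCl, Et3N, THF, −20 °C; then 6, LiCl, −20 °C → rt
Reagents that add atoms: (S)-4-benzyl-2-oxazolidinone (6), O=C1OC[C@H](Cc2ccccc2)N1
Why: N-acylation of the oxazolidinone through the mixed pivalic anhydride (LiCl-assisted), a standard imide synthesis in which the styrene-conjugated alkene has no reason to migrate.

**Step 4**
Reactants: 9 vanillin (4-hydroxy-3-methoxybenzaldehyde); 2 p-toluenesulfonyl chloride
Product: 10 4-formyl-2-methoxyphenyl 4-methylbenzenesulfonate
Conditions: Et3N, DMAP (cat.), CH2Cl2, 0 °C → rt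
Reagents that add atoms: p-toluenesulfonyl chloride (2), Cc1ccc(cc1)S(Cl)(=O)=O
Why: O-sulfonylation of a phenol, which makes the aldehyde more electrophilic for the aldol and the later benzylic C–O bond resistant to ionisation.

**Step 5**
Reactants: 8 (S)-4-benzyl-3-{(E)-4-[3,5-dimethoxy-4-(tosyloxy)phenyl]but-3-enoyl}oxazolidin-2-one; 10 4-formyl-2-methoxyphenyl 4-methylbenzenesulfonate
Product: 13 (S)-4-benzyl-3-{(2S,3S)-3-hydroxy-3-[3-methoxy-4-(tosyloxy)phenyl]-2-[(E)-2-(3,5-dimethoxy-4-(tosyloxy)phenyl)ethenyl]propanoyl}oxazolidin-2-one, via boron dienolate 11 (not isolated), via boron aldolate 12 (not isolated)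
Conditions: Bu2BOTf, i-Pr2NEt, CH2Cl2, −78 → 0 °C; then 10, −78 → 0 °C; pH 7 buffer, MeOH, 30% H2O2 (14), 0 °C
Reagents that add atoms: none
Why: Evans syn aldol reaction in which the (Z)-dibutylboron dienolate reacts at its α-carbon through a closed chair (Zimmerman–Traxler) transition state on the face away from the benzyl group of the (S)-auxiliary, which should set the (2S,3S) pair of centres (α-CH and ArCH–OH) in one step.

**Step 6**
Reactants: 13 the aldol adduct; 14 hydrogen peroxide
Product: 16 (2S,3S)-3-hydroxy-3-[3-methoxy-4-(tosyloxy)phenyl]-2-[(E)-2-(3,5-dimethoxy-4-(tosyloxy)phenyl)ethenyl]propanoic acid, via lithium peroxycarboxylate 15 (not isolated)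
Conditions: LiOH·H2O, 30% H2O2, THF–H2O, 0 °C; aq. Na2SO3; 1 M HCl to pH 2
Reagents that add atoms: hydrogen peroxide (14), OO
Why: Standard LiOOH cleavage of an N-acyl oxazolidinone at the exocyclic carbonyl followed by sulfite reduction of the peroxy acid, conditions under which the aryl sulfonates and both stereocentres should be untouched.

**Step 7**
Reactants: 16 the syn β-hydroxy acid; 17 dimethoxymethane
Product: 21 (3S,3aR,6S,6aS)-3-[3,5-dimethoxy-4-(tosyloxy)phenyl]-6-[3-methoxy-4-(tosyloxy)phenyl]tetrahydro-1H,3H-furo[3,4-c]furan-1-one, via bis(trimethylsilyl) derivative 18 (not isolated), via 1,3-dioxan-4-one 19 (not isolated), via oxocarbenium ion 20 (not isolated)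
Conditions: (i) HN(SiMe3)2, Me3SiCl (cat.), CH2Cl2, 40 °C, then evaporation; (ii) 17 (1.05 equiv), Me3SiOTf (0.2 equiv), 2,6-di-tert-butyl-4-methylpyridine (0.1 equiv), CH2Cl2, −40 → 0 °C; Et3N quench
Reagents that add atoms: dimethoxymethane (17), COCOC
Why: Proposed new method: after silylation, Me3SiOTf-catalysed acetal exchange with dimethoxymethane (a known way to 1,3-dioxan-4-ones from silylated β-hydroxy acids) should give the cis-5,6-disubstituted acylal 19, whose O–CH2–O(C=O) unit ionises at the acyloxy side to the oxocarbenium ion 20 with the silyl carboxylate held on the neighbouring carbon; the closest known reaction types are the Lewis-acid opening of 1,3-dioxan-4-ones at the acetal carbon by π-nucleophiles, the oxonium-Prins closure of 4-arylbut-3-en-1-ols to 2,3-disubstituted tetrahydrofurans and the 5-endo halolactonisation of (E)-4-arylbut-3-enoic acids, here merged with carbon as the electrophile. The tetrahydrofuran ring closes by attack of the styrene β-carbon on the O=CH2+ carbon (five-membered, alkene exocyclic and C=O+ endocyclic to the new ring), and the lactone ring closes by addition of the carboxyl oxygen to the benzylic carbon (five-membered, endo with respect to the former alkene), which releases Me3Si+ and turns the catalyst over. The new ring-fusion centre (the CH bonded to the CH2) is controlled by the existing α-stereocentre, because the O=CH2+ arm and the carboxyl arm both hang from that carbon and can reach the alkene only from opposite faces, which is possible only in the cis-fused bicycle. The new lactone ArCH–O centre is controlled by the (E)-geometry of the alkene, since anti addition of carbon and oxygen across it places the aryl group on the convex face. The step needs C-attack at the styrene β-carbon to win over 2-oxonia-Cope rearrangement and over ionisation of the benzylic C–O bonds, and this is secured by the two electron-poor aryl sulfonate rings, which disfavour both side reactions, and by the carboxyl participation, which drives closure on the productive alkene face.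

**Step 8**
Reactants: 21 the furofuranone bis-tosylate
Product: 22 (3S,3aR,6S,6aS)-3-(4-hydroxy-3,5-dimethoxyphenyl)-6-(4-hydroxy-3-methoxyphenyl)tetrahydro-1H,3H-furo[3,4-c]furan-1-one
Conditions: Mg turnings (excess), MeOH–THF, rt, sonication; then aq. NH4Cl
Reagents that add atoms: none
Why: Reductive desulfonylation of aryl sulfonates by electron transfer from Mg in MeOH (S–O cleavage), a method that makes or breaks no bond at any of the four stereocentres and should leave the γ-lactone and the benzylic ethers intact.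

**Compound list**

1 | syringaldehyde (4-hydroxy-3,5-dimethoxybenzaldehyde) | COc1cc(C=O)cc(OC)c1O | starting material
2 | p-toluenesulfonyl chloride | Cc1ccc(cc1)S(Cl)(=O)=O | starting material
3 | 4-formyl-2,6-dimethoxyphenyl 4-methylbenzenesulfonate | COc1cc(C=O)cc(OC)c1OS(=O)(=O)c1ccc(C)cc1 | intermediate
4 | (2-carboxyethyl)triphenylphosphonium bromide | OC(=O)CC[P+](c1ccccc1)(c1ccccc1)c1ccccc1.[Br-] | starting material
5 | (E)-4-[3,5-dimethoxy-4-(tosyloxy)phenyl]but-3-enoic acid | OC(=O)C/C=C/c1cc(OC)c(OS(=O)(=O)c2ccc(C)cc2)c(OC)c1 | intermediate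
6 | (S)-4-benzyl-2-oxazolidinone | O=C1OC[C@H](Cc2ccccc2)N1 | starting material
7 | mixed anhydride of acid 5 with pivalic acid | CC(C)(C)C(=O)OC(=O)C/C=C/c1cc(OC)c(OS(=O)(=O)c2ccc(C)cc2)c(OC)c1 | intermediate
8 | (S)-4-benzyl-3-{(E)-4-[3,5-dimethoxy-4-(tosyloxy)phenyl]but-3-enoyl}oxazolidin-2-one | O=C1OC[C@H](Cc2ccccc2)N1C(=O)C/C=C/c1cc(OC)c(OS(=O)(=O)c2ccc(C)cc2)c(OC)c1 | intermediate
9 | vanillin (4-hydroxy-3-methoxybenzaldehyde) | COc1cc(C=O)ccc1O | starting material
10 | 4-formyl-2-methoxyphenyl 4-methylbenzenesulfonate | COc1cc(C=O)ccc1OS(=O)(=O)c1ccc(C)cc1 | intermediate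
11 | dibutylboron (Z)-dienolate of imide 8 | CCCCB(CCCC)O/C(=C\C=C\c1cc(OC)c(OS(=O)(=O)c2ccc(C)cc2)c(OC)c1)N1C(=O)OC[C@@H]1Cc1ccccc1 | intermediate
12 | dibutylboron aldolate of adduct 13 | CCCCB(CCCC)O[C@H](c1ccc(OS(=O)(=O)c2ccc(C)cc2)c(OC)c1)[C@H](/C=C/c1cc(OC)c(OS(=O)(=O)c2ccc(C)cc2)c(OC)c1)C(=O)N1C(=O)OC[C@@H]1Cc1ccccc1 | intermediate
13 | (S)-4-benzyl-3-{(2S,3S)-3-hydroxy-3-[3-methoxy-4-(tosyloxy)phenyl]-2-[(E)-2-(3,5-dimethoxy-4-(tosyloxy)phenyl)ethenyl]propanoyl}oxazolidin-2-one | O=C1OC[C@H](Cc2ccccc2)N1C(=O)[C@@H](/C=C/c1cc(OC)c(OS(=O)(=O)c2ccc(C)cc2)c(OC)c1)[C@H](O)c1ccc(OS(=O)(=O)c2ccc(C)cc2)c(OC)c1 | intermediate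
14 | hydrogen peroxide | OO | starting material
15 | lithium (2S,3S)-peroxycarboxylate corresponding to acid 16 | [Li+].[O-]OC(=O)[C@@H](/C=C/c1cc(OC)c(OS(=O)(=O)c2ccc(C)cc2)c(OC)c1)[C@H](O)c1ccc(OS(=O)(=O)c2ccc(C)cc2)c(OC)c1 | intermediate
16 | (2S,3S)-3-hydroxy-3-[3-methoxy-4-(tosyloxy)phenyl]-2-[(E)-2-(3,5-dimethoxy-4-(tosyloxy)phenyl)ethenyl]propanoic acid | OC(=O)[C@@H](/C=C/c1cc(OC)c(OS(=O)(=O)c2ccc(C)cc2)c(OC)c1)[C@H](O)c1ccc(OS(=O)(=O)c2ccc(C)cc2)c(OC)c1 | intermediate
17 | dimethoxymethane | COCOC | starting material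
18 | trimethylsilyl (2S,3S)-3-(trimethylsilyloxy) ester-ether of acid 16 | C[Si](C)(C)OC(=O)[C@@H](/C=C/c1cc(OC)c(OS(=O)(=O)c2ccc(C)cc2)c(OC)c1)[C@H](O[Si](C)(C)C)c1ccc(OS(=O)(=O)c2ccc(C)cc2)c(OC)c1 | intermediate
19 | (5S,6S)-6-[3-methoxy-4-(tosyloxy)phenyl]-5-[(E)-2-(3,5-dimethoxy-4-(tosyloxy)phenyl)ethenyl]-1,3-dioxan-4-one | O=C1OCO[C@H](c2ccc(OS(=O)(=O)c3ccc(C)cc3)c(OC)c2)[C@@H]1/C=C/c1cc(OC)c(OS(=O)(=O)c2ccc(C)cc2)c(OC)c1 | intermediate
20 | O-methylidene oxocarbenium trifluoromethanesulfonate of the trimethylsilyl ester (from 19) | C=[O+][C@H](c1ccc(OS(=O)(=O)c2ccc(C)cc2)c(OC)c1)[C@H](/C=C/c1cc(OC)c(OS(=O)(=O)c2ccc(C)cc2)c(OC)c1)C(=O)O[Si](C)(C)C.[O-]S(=O)(=O)C(F)(F)F | intermediate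
21 | (3S,3aR,6S,6aS)-3-[3,5-dimethoxy-4-(tosyloxy)phenyl]-6-[3-methoxy-4-(tosyloxy)phenyl]tetrahydro-1H,3H-furo[3,4-c]furan-1-one | COc1cc([C@H]2OC[C@H]3[C@@H]2C(=O)O[C@@H]3c2cc(OC)c(OS(=O)(=O)c4ccc(C)cc4)c(OC)c2)ccc1OS(=O)(=O)c1ccc(C)cc1 | intermediate
22 | (3S,3aR,6S,6aS)-3-(4-hydroxy-3,5-dimethoxyphenyl)-6-(4-hydroxy-3-methoxyphenyl)tetrahydro-1H,3H-furo[3,4-c]furan-1-one | COc1cc([C@H]2OC[C@H]3[C@@H]2C(=O)O[C@@H]3c2cc(OC)c(O)c(OC)c2)ccc1O | target

**Totals and risks**

Total step count: 8. Longest linear sequence: 7 steps (steps 1, 2, 3, 5, 6, 7, 8).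

Steps most likely to fail:

Step 7. What may go wrong: the acylal may resist ionisation at the acyloxy side, or the oxocarbenium ion may rearrange by 2-oxonia-Cope shift. It may also add to the alkene face on which the carboxyl group cannot follow, or reversible benzylic ionisation may erode configuration.

Step 5. What may go wrong: loss of α-regioselectivity or of facial control in the addition of the aryl-conjugated dienolate, or incomplete enolisation. The fallback sets out from 10 and returns at 13. The parent dienolate is used instead: (S)-4-benzyl-3-[(E)-but-2-enoyl]oxazolidin-2-one F1 is enolised with Bu2BOTf and Et3N and added to 10 in a deconjugative Evans aldol reaction, which should give the α-vinyl syn aldol adduct F2. The aryl group is then attached by cross-metathesis of F2 with 2,6-dimethoxy-4-vinylphenyl 4-methylbenzenesulfonate F3 (made from 3 with Ph3P=CH2) under the second-generation Grubbs catalyst in CH2Cl2 at 40 °C, which gives 13.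

Step 8. What may go wrong: slow electron transfer to the di-ortho-substituted sulfonate, or methanolysis of the lactone by the magnesium methoxide that forms. The fallback sets out from 21 and returns at 22. KOH in MeOH–H2O at 60 °C opens the lactone and cleaves both sulfonates by attack at sulfur, and acidification should give the seco hydroxy acid F4. The lactone is then re-closed by carboxyl activation with N-(3-dimethylaminopropyl)-N'-ethylcarbodiimide hydrochloride in CH2Cl2, so that the benzylic C–O bond is not broken, which gives 22.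

**Further compounds**

F1 | step 5 | (S)-4-benzyl-3-[(E)-but-2-enoyl]oxazolidin-2-one | C/C=C/C(=O)N1C(=O)OC[C@@H]1Cc1ccccc1
F2 | step 5 | (S)-4-benzyl-3-{(2S,3S)-2-ethenyl-3-hydroxy-3-[3-methoxy-4-(tosyloxy)phenyl]propanoyl}oxazolidin-2-one | O=C1OC[C@H](Cc2ccccc2)N1C(=O)[C@@H](C=C)[C@H](O)c1ccc(OS(=O)(=O)c2ccc(C)cc2)c(OC)c1
F3 | step 5 | 2,6-dimethoxy-4-vinylphenyl 4-methylbenzenesulfonate | C=Cc1cc(OC)c(OS(=O)(=O)c2ccc(C)cc2)c(OC)c1
F4 | step 8 | (2S,3S,4R)-4-[(S)-hydroxy(4-hydroxy-3,5-dimethoxyphenyl)methyl]-2-(4-hydroxy-3-methoxyphenyl)tetrahydrofuran-3-carboxylic acid | COc1cc([C@H]2OC[C@H]([C@H](O)c3cc(OC)c(O)c(OC)c3)[C@@H]2C(=O)O)ccc1O
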